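## Structural features

Silyhermin B (24) has five rings. A 5,7-dihydroxychroman-4-one (aromatic ring A fused to the dihydropyranone ring C) carries benzene ring B at C2. Ring B is also the benzo ring of a 2,3-dihydrobenzofuran (ring D, fused at C3a'–C7a'), which bears a 4-hydroxy-3-methoxyphenyl group (ring E) at C2' and a hydroxymethyl group at C3'.

Ring B is 1,2,3,5-tetrasubstituted: O1' at C7a', a free hydroxyl at C7', C3' at C3a', and the flavanone C2 at C5', para to O1'.

There are three stereocentres. C2' (R) and C3' (S) are adjacent and trans on ring D. C2 (S) stands alone, four bonds from C3' across the flat ring B, so no substrate relay can reach it.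

The fragile parts are:
- the flavanone, which base opens by retro-oxa-Michael reaction with loss of C2;
- the benzylic aryl ether bonds C2–O1 and C2'–O1', which are open to acid ionisation, hydrogenolysis and dehydrogenation;
- four phenols, a primary alcohol and three electron-rich arenes.

The real difficulty is absolute control at C2 independent of the C2'/C3' pair; the trans ring D is the thermodynamic arrangement and is less demanding.

The key step uses the para relation of O1' and C5'. A vinyl group at C5' is an electron-rich styrene whose two carbons become C2 and C3. Ring A enters as the oxa-diene O1=C8a–C4a=C4 of an ortho-quinone methide whose methide carbon already carries the oxygen of the later C4 carbonyl.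

## Logic of the disconnections

**24 to 23.** Five O–CH2Ph bonds are cut. One kind of protecting group, removable under neutral conditions, keeps the flavanone away from base and leaves the polyphenol to the last step. The forward step must spare C2–O1, C2'–O1' and the ketone.

**23 to 22 to 21.** The C4 carbonyl is traced back to C4–OH and then C4–OMe. No skeletal bond is cut; the change exposes the [4+2] retron of ring C with the C4 oxygen already in place. The forward steps must ionise only C4–OMe, the benzylic position flanked by three oxygen donors of ring A, and must oxidise without touching C2'–H. Because C4 is flattened, isomers of the wrong relative configuration have to be removed at 21.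

**21 to 16 and 19 (through 20).** C3–C4 and O1–C2 are cut. The cut is convergent and creates C2 in a bond-forming event that a chiral acid can control. 21 (five rings, four stereocentres) becomes 16 (three rings, two stereocentres) and achiral 19. The forward step demands facial control at a cation by its counter-anion, cis ring closure, and attack by the vinyl group in preference to any arene.

**19 to 18 to 17.** The two acetal C–O bonds and two O–CH2Ph bonds are cut. The free hydroxyl ortho to the acetal is kept as the hydrogen-bond handle for the catalyst. Dibenzylation must spare the chelated hydroxyl, and 19 must be made free of soluble acid or base.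

**16 to 15.** The C5'–vinyl bond is cut. A bromide survives the acidic closure of ring D, which a styrene would not, and it is converted into the vinyl group in one step. The coupling must tolerate three benzyl ethers.

**15 to 14.** Two O–CH2Ph bonds (phenol and primary alcohol) are cut; both form in one operation.

**14 to 12 (through 13).** O1'–C2' is cut. The benzylic carbon para to an alkoxy group ionises easily, and only the catechol hydroxyl ortho to the side chain can reach it, so the two ring B oxygens need no differentiation. Ring D and the C2' stereocentre disappear, leaving an acyclic 1,3-diol. C3' must already be in place; it then sets C2' under thermodynamic control, and the carbinol configuration of 12 is irrelevant.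

**12 to 11.** The primary alcohol is traced back to the acyl group bound to the auxiliary. Reductive cleavage must avoid retro-aldol reaction.

**11 to 8 and 9 (through 10).** C2'–C3' is cut at the aldol retron. The bond joins the two aryl-bearing carbons and places the auxiliary-controlled centre at C3'. The forward step needs a Z-enolate and facial control by the auxiliary.

**8 to 6 (through 7), then 6 to 3 to 2 to 1.** The N–acyl bond, the bond between the benzylic carbon and the carboxyl carbon (one-carbon homologation of an aldehyde), and the two acetal protecting groups are cut. 1 already has the full 1,2,3,5 pattern of ring B with bromine para to the future O1', so no regiochemical problem remains. The homologation must run under basic conditions.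

## Other disconnections considered

**Alternative 1:** The cut is O1'–C2', made from a diarylpropane with no oxygen at C2'. The precursor is methyl 3-(benzyloxy)-5-[(2S)-1-{[tert-butyl(dimethyl)silyl]oxy}-3-(4-hydroxy-3-methoxyphenyl)propan-2-yl]-4-hydroxybenzoate A1. Anodic oxidation at graphite would turn its 4-alkylguaiacol unit into a para-quinone methide, and the ring B phenol would add to the methide carbon to give the trans dihydrobenzofuran ester A2.

- In its favour: no chemical oxidant, no benzylic hydroxyl to install, a biomimetic intermediate, and ring E arrives with its phenol free.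
- Against it here: two phenols and a product that is still an oxidisable guaiacol with a benzylic C2'–H compete at the anode, so over-oxidation toward the benzofuran is a risk. The solvent may capture the methide. The C5' ester needs three steps (reduction, oxidation, olefination) to become the vinyl group, against one step from bromide 15.
- Comparison: on the ring D bond it is the equal of the chosen plan. Step 7 forms the same bond through the same kind of para-oxygen-stabilised benzylic electrophile with the same thermodynamic trans control. It is the better in redox economy at C2' and worse in chemoselectivity and in the C5' handle. Like the other alternatives it leaves C2 unsolved, so a step like step 12 would still be needed.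

**Alternative 2:** The cut is C3a'–C4' and C7a'–C7', so ring B is built last around a finished ring D precursor. The trans lactone A3 would be converted into its silyl ketene acetal A4, which would add to methyl 3-bromocoumalate A5. Decarboxylative retro-[4+2] reaction and β-elimination of the silyloxy group would then aromatise ring B to give A6.

- In its favour: the awkward tetrasubstituted ring B is assembled regiospecifically by a known pyrone benzannulation. The lactone stereocentres can be set by established lignan-lactone chemistry. No arylacetic acid of ring B is needed, so the homologation of steps 2 and 3 is avoided; on that point it is the better.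
- Against it here: A6 has bromine at C7', where 24 needs oxygen, and an ester at C5'. That costs a C–Br to C–OH conversion plus the three-step ester-to-vinyl change. In the aromatisation, the acetal carbon C7a' carries two possible leaving groups, and expulsion of the ring oxygen would open ring D.
- Comparison: its key step is better precedented than step 12 and equal in convergence for ring B. It is longer overall because of the two functional-group corrections, and it does not address C2.

**Alternative 3:** The cut is C2'–C3'. The aryl diazoacetate A7 would undergo intramolecular carbenoid insertion into the O-benzylic C–H bond under a chiral divalent rhodium carboxylate dimer. This would give the cis ester A8, which an alkoxide base would epimerise at C3' to the trans ester A9.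

- In its favour: it is catalytic in chirality, sets both ring D centres in one flask, belongs to a well-established reaction class for exactly this ring system, and carries the same bromide handle as 15.
- Against it here: the 7'-O-benzyl group offers competing benzylic C–H bonds (six-membered insertion). The basic epimerisation can open ring D by β-elimination of O1' from the ester enolate. A diazo compound must be handled. The same ring B arylacetic ester is needed, so steps 1 to 3 are not saved.
- Comparison: on precedent and atom economy its key step is the better. In step count from the arylacetic acid to 14 it is about equal (etherification, diazo transfer, insertion with epimerisation, reduction, against acylation, aldol, reduction, ring closure). In chemoselectivity it is the weaker. It again leaves C2 open.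

The auxiliary route to 16 was preferred because its stereochemical outcome is the most predictable and the catechol needs no differentiation. The product of any of the three alternatives could feed the same key step.

Key step: step 12

**Remarks on the chemistry**

- Assumption: 1, 9, 17 and both antipodes of 4-benzyl-1,3-oxazolidin-2-one are taken as catalogue compounds.
- The sense of induction of the chiral acid in step 12 cannot be derived with confidence. The antipode that gives 2S is to be fixed on 4-methoxystyrene before 16 is committed.
- Structure check: (2S,4S) in 21 is the 2,4-cis arrangement, (2'R,3'S) is the trans ring D, and 21 carries five benzyl ethers. No connectivity needed correction.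
- Design changes to the precursors: the vinyl group of 16 comes from a bromide rather than an aldehyde; 19 is made amine-free and used fresh; an N-triflyl phosphoramide replaces a plain phosphoric acid.

## Route

Step 1
Reactants: 1 5-bromo-2,3-dihydroxybenzaldehyde
Product: 2 5-bromo-2,3-bis(methoxymethoxy)benzaldehyde
Conditions: MOMCl (2.6 equiv), iPr2NEt (3 equiv), CH2Cl2, 0 °C to rt
Reagents that add atoms: chloromethyl methyl ether, COCCl
Why: O-alkylation of both phenols with a reactive chloromethyl ether (the chelated 2-OH needs the excess and the warm-up); MOM survives every basic step up to 12 and leaves in the same acidic operation that closes ring D.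

Step 2
Reactants: 2 5-bromo-2,3-bis(methoxymethoxy)benzaldehyde
Product: 3 1-[5-bromo-2,3-bis(methoxymethoxy)phenyl]-2,2,2-trichloroethan-1-ol (racemic)
Conditions: CHCl3 (solvent), DBU (1 equiv), rt
Reagents that add atoms: chloroform, ClC(Cl)Cl
Why: Amidine-promoted addition of the trichloromethyl anion to a non-enolisable aromatic aldehyde, without Cannizzaro chemistry; the racemic carbinol centre is removed in step 3.

Step 3
Reactants: 3 1-[5-bromo-2,3-bis(methoxymethoxy)phenyl]-2,2,2-trichloroethan-1-ol
Product: 6 [5-bromo-2,3-bis(methoxymethoxy)phenyl]acetic acid, via dichlorooxirane 4 (not isolated), via arylacetyl chloride 5 (not isolated)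
Conditions: NaBH4 (3 equiv), NaOH (3.5 equiv), t-BuOH/H2O, 55 °C; then citric acid to pH 4, 0 °C
Reagents that add atoms: sodium hydroxide, [Na+].[OH-] (one carboxyl oxygen)
Why: Reductive Jocic–Reeve homologation: the alkoxide closes to 4, hydride opens it at the benzylic carbon, the α-chloro alkoxide collapses to 5 and hydroxide hydrolyses it, a net one-carbon extension of the aldehyde to the arylacetic acid; MOM ethers and the aryl bromide are inert to borohydride and hydroxide.

Step 4
Reactants: 6 [5-bromo-2,3-bis(methoxymethoxy)phenyl]acetic acid
Product: 8 (4R)-4-benzyl-3-{[5-bromo-2,3-bis(methoxymethoxy)phenyl]acetyl}-1,3-oxazolidin-2-one, via mixed pivalic anhydride 7 (not isolated)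
Conditions: PivCl, Et3N, THF, −20 °C; then LiCl, (R)-4-benzyl-1,3-oxazolidin-2-one, −20 °C to rt
Reagents that add atoms: (R)-4-benzyl-1,3-oxazolidin-2-one, O=C1N[C@H](Cc2ccccc2)CO1
Why: N-acylation of the auxiliary through 7, attacked at the less hindered arylacetyl carbonyl; LiCl/Et3N avoids a strong base that would enolise the acidic arylacetyl unit.

Step 5
Reactants: 8 (4R)-4-benzyl-3-{[5-bromo-2,3-bis(methoxymethoxy)phenyl]acetyl}-1,3-oxazolidin-2-one; 9 4-(benzyloxy)-3-methoxybenzaldehyde
Product: 11 (4R)-4-benzyl-3-{(2R,3R)-3-[4-(benzyloxy)-3-methoxyphenyl]-2-[5-bromo-2,3-bis(methoxymethoxy)phenyl]-3-hydroxypropanoyl}-1,3-oxazolidin-2-one, via dibutylboron Z-enolate 10 (not isolated)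
Conditions: Bu2BOTf (1.2 equiv), iPr2NEt (1.4 equiv), CH2Cl2, −78 to 0 °C; 9, −78 to 0 °C; pH 7 buffer, MeOH, H2O2, 0 °C
Reagents that add atoms: none
Why: Evans syn-aldol: soft enolisation gives 10, which reacts through a chair Zimmerman–Traxler transition state on the face away from the benzyl group of the (R)-auxiliary, fixing the α-aryl centre (2R in 11, later 3'S) and the syn carbinol (3R); only the α-centre is needed later, since the carbinol carbon is planarised in step 7.

Step 6
Reactants: 11 (4R)-4-benzyl-3-{(2R,3R)-3-[4-(benzyloxy)-3-methoxyphenyl]-2-[5-bromo-2,3-bis(methoxymethoxy)phenyl]-3-hydroxypropanoyl}-1,3-oxazolidin-2-one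
Product: 12 (1R,2S)-1-[4-(benzyloxy)-3-methoxyphenyl]-2-[5-bromo-2,3-bis(methoxymethoxy)phenyl]propane-1,3-diol
Conditions: LiBH4 (2 equiv), H2O (1 equiv), THF, 0 °C
Reagents that add atoms: none
Why: Reductive cleavage of the N-acyl oxazolidinone (hydride attack at the exocyclic carbonyl) gives the primary alcohol and returns the auxiliary; low temperature keeps retro-aldol reaction and epimerisation of the α-aryl centre in check.

Step 7
Reactants: 12 (1R,2S)-1-[4-(benzyloxy)-3-methoxyphenyl]-2-[5-bromo-2,3-bis(methoxymethoxy)phenyl]propane-1,3-diol
Product: 14 (2R,3S)-2-[4-(benzyloxy)-3-methoxyphenyl]-5-bromo-3-(hydroxymethyl)-2,3-dihydro-1-benzofuran-7-ol, via catechol diol 13 (not isolated)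
Conditions: HCl (1.25 M in MeOH), 0 to 40 °C
Reagents that add atoms: none
Why: Acidic methanol removes both MOM acetals (13, formaldehyde trapped as its dimethyl acetal) and then ionises the benzylic alcohol to a cation stabilised by the para-benzyloxy group; the only catechol hydroxyl that can reach it closes the five-membered ring (SN1 etherification), and because cis and trans products interconvert through the same cation the aryl group settles trans to the C3' substituent, so C3' sets C2' (R) under thermodynamic control.

Step 8
Reactants: 14 (2R,3S)-2-[4-(benzyloxy)-3-methoxyphenyl]-5-bromo-3-(hydroxymethyl)-2,3-dihydro-1-benzofuran-7-ol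
Product: 15 (2R,3S)-7-(benzyloxy)-2-[4-(benzyloxy)-3-methoxyphenyl]-3-[(benzyloxy)methyl]-5-bromo-2,3-dihydro-1-benzofuran
Conditions: NaH (2.5 equiv), BnBr (2.4 equiv), Bu4NI (cat.), DMF, 0 °C to rt
Reagents that add atoms: benzyl bromide, BrCc1ccccc1
Why: Double Williamson etherification of the phenol and the primary alcohol; benzyl is chosen so that all five protecting groups of 23 fall in one neutral hydrogenolysis.

Step 9
Reactants: 15 (2R,3S)-7-(benzyloxy)-2-[4-(benzyloxy)-3-methoxyphenyl]-3-[(benzyloxy)methyl]-5-bromo-2,3-dihydro-1-benzofuran
Product: 16 (2R,3S)-7-(benzyloxy)-2-[4-(benzyloxy)-3-methoxyphenyl]-3-[(benzyloxy)methyl]-5-ethenyl-2,3-dihydro-1-benzofuran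
Conditions: vinylboronic acid pinacol ester (1.5 equiv), PdCl2(dppf) (5 mol%), K2CO3, 1,4-dioxane/H2O, 85 °C
Reagents that add atoms: vinylboronic acid pinacol ester, C=CB1OC(C)(C)C(C)(C)O1
Why: Suzuki–Miyaura coupling at the only C–Br bond; benzyl ethers and ring D are inert to aqueous carbonate, and the vinyl group is installed only now because it would not survive the acid of step 7.

Step 10
Reactants: 17 2,4,6-trihydroxybenzaldehyde
Product: 18 2,4-bis(benzyloxy)-6-hydroxybenzaldehyde
Conditions: BnBr (2.05 equiv), K2CO3 (2.2 equiv), DMF, 0 °C to rt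
Reagents that add atoms: benzyl bromide, BrCc1ccccc1
Why: Williamson etherification of the 4-OH and one 2-OH; the remaining hydroxyl is locked in a hydrogen bond to the formyl group and is the least nucleophilic, so two equivalents stop at the dibenzyl ether.

Step 11
Reactants: 18 2,4-bis(benzyloxy)-6-hydroxybenzaldehyde
Product: 19 3,5-bis(benzyloxy)-2-(dimethoxymethyl)phenol
Conditions: HC(OMe)3 (5 equiv), MeOH, Amberlyst 15 (cat.), rt; filtration through basic alumina, concentration, used at once
Reagents that add atoms: methanol, CO; trimethyl orthoformate, COC(OC)OC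
Why: Acid-catalysed acetalisation driven by the orthoformate as water scavenger; the solid acid is filtered off so that no soluble acid or amine reaches the chiral catalyst of step 12, and the labile electron-rich acetal is not stored or chromatographed on silica.

Step 12
Reactants: 16 (2R,3S)-7-(benzyloxy)-2-[4-(benzyloxy)-3-methoxyphenyl]-3-[(benzyloxy)methyl]-5-ethenyl-2,3-dihydro-1-benzofuran; 19 3,5-bis(benzyloxy)-2-(dimethoxymethyl)phenol
Product: 21 (2S,4S)-5,7-bis(benzyloxy)-2-{(2R,3S)-7-(benzyloxy)-2-[4-(benzyloxy)-3-methoxyphenyl]-3-[(benzyloxy)methyl]-2,3-dihydro-1-benzofuran-5-yl}-4-methoxy-3,4-dihydro-2H-chromene, via alkoxy o-quinone methide 20 (not isolated)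
Conditions: 19 (1.5 equiv, added over 6 h), 3,3'-bis(2,4,6-triisopropylphenyl)-1,1'-binaphthyl-2,2'-diyl N-triflyl phosphoramide (10 mol%, the antipode that furnishes 2S in 21), 5 Å MS, toluene, −30 °C
Reagents that add atoms: none
Why: Proposed new method: the chiral acid protonates one methoxy group of 19 and methanol leaves, giving the phenol-bearing oxocarbenium ion (the protonated form of 20) as a hydrogen-bonded ion pair with the chiral phosphoramide anion; the terminal carbon of the vinyl group of 16 attacks the cationic carbon (C3–C4), the benzylic cation so formed at C2 is stabilised by O1' para to it, and the phenol oxygen collapses onto it (O1–C2). The closest known reaction types are the chiral N-triflyl phosphoramide-catalysed [4+2] additions of ortho-quinone methides from ortho-hydroxybenzyl alcohols to styrenes and the achiral acid-promoted chroman synthesis from salicylaldehyde acetals and alkenes; an alkoxy-substituted methide under chiral-anion control has not been shown. Ring C closes as a stepwise inverse-demand oxa-[4+2] annulation, the second bond being a six-membered ring closure by O-capture of a cation. C4 is set by the chiral anion, which is anchored by the phenol O–H···O=P hydrogen bond and whose 3,3'-aryl groups leave one face of the cationic carbon open; C2 is set relative to C4 by the cis preference of ring closure (aryl and methoxy both pseudo-equatorial in a half-chair), so the catalyst reaches C2 through C4, the C2'/C3' centres of 16 being five bonds away and without influence. The step needs attack by the vinyl group and not by the arene rings (the para-alkoxystyrene terminus is the most nucleophilic and least hindered π-site, and the cationic carbon is flanked by two ortho substituents), cross-reaction and not self-condensation of 19 (slow addition keeps 19 dilute against 16), ring closure and not methanol capture of the C2 cation (sieves), and ionisation of 19 but not of the product ether (an acetal ionises far more readily than the C4–OMe bond of 21 at low temperature). If the anion fixes C4, any 2,4-trans isomer carries the wrong C2, so trans isomers are to be removed by chromatography here, before C4 is flattened.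

Step 13
Reactants: 21 (2S,4S)-5,7-bis(benzyloxy)-2-{(2R,3S)-7-(benzyloxy)-2-[4-(benzyloxy)-3-methoxyphenyl]-3-[(benzyloxy)methyl]-2,3-dihydro-1-benzofuran-5-yl}-4-methoxy-3,4-dihydro-2H-chromene
Product: 22 (2S)-5,7-bis(benzyloxy)-2-{(2R,3S)-7-(benzyloxy)-2-[4-(benzyloxy)-3-methoxyphenyl]-3-[(benzyloxy)methyl]-2,3-dihydro-1-benzofuran-5-yl}-3,4-dihydro-2H-chromen-4-ol (C4 epimer mixture)
Conditions: PPTS (0.2 equiv), THF/H2O (3:1), 0.01 M, 40 °C
Reagents that add atoms: water, O
Why: SN1 hydrolysis of a benzylic methyl ether: C4 is flanked by the 5- and 7-alkoxy groups and O1 (ortho, para, ortho donors) and ionises under acid far milder than C2–O1 or C2'–O1' would need; excess water at high dilution returns the cation as the alcohol, whose C4 configuration is irrelevant.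

Step 14
Reactants: 22 (2S)-5,7-bis(benzyloxy)-2-{(2R,3S)-7-(benzyloxy)-2-[4-(benzyloxy)-3-methoxyphenyl]-3-[(benzyloxy)methyl]-2,3-dihydro-1-benzofuran-5-yl}-3,4-dihydro-2H-chromen-4-ol
Product: 23 (2S)-5,7-bis(benzyloxy)-2-{(2R,3S)-7-(benzyloxy)-2-[4-(benzyloxy)-3-methoxyphenyl]-3-[(benzyloxy)methyl]-2,3-dihydro-1-benzofuran-5-yl}-2,3-dihydro-4H-chromen-4-one
Conditions: Dess–Martin periodinane (1.5 equiv), NaHCO3, CH2Cl2, 0 °C to rt
Reagents that add atoms: none
Why: Dess–Martin oxidation of a secondary benzylic alcohol to the aryl ketone under buffered conditions, so the flavan-4-ol does not ionise and the flavanone does not open to the chalcone; C2 is untouched.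

Step 15
Reactants: 23 (2S)-5,7-bis(benzyloxy)-2-{(2R,3S)-7-(benzyloxy)-2-[4-(benzyloxy)-3-methoxyphenyl]-3-[(benzyloxy)methyl]-2,3-dihydro-1-benzofuran-5-yl}-2,3-dihydro-4H-chromen-4-one
Product: 24 silyhermin B, (2S)-5,7-dihydroxy-2-[(2R,3S)-7-hydroxy-2-(4-hydroxy-3-methoxyphenyl)-3-(hydroxymethyl)-2,3-dihydro-1-benzofuran-5-yl]-2,3-dihydro-4H-chromen-4-one
Conditions: H2 (1 atm), 10% Pd/C, EtOAc/MeOH (1:1), rt
Reagents that add atoms: none
Why: Heterogeneous hydrogenolysis of four aryl benzyl ethers and one alkyl benzyl ether under neutral conditions; without base the 5-hydroxyflavanone keeps its C2 configuration, and the reaction is stopped at complete debenzylation to spare the benzylic C–O bonds of rings C and D.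

## Compound list

1 | 5-bromo-2,3-dihydroxybenzaldehyde | O=Cc1cc(Br)cc(O)c1O | starting material
2 | 5-bromo-2,3-bis(methoxymethoxy)benzaldehyde | COCOc1cc(Br)cc(C=O)c1OCOC | intermediate
3 | 1-[5-bromo-2,3-bis(methoxymethoxy)phenyl]-2,2,2-trichloroethan-1-ol (racemic) | OC(c1cc(Br)cc(OCOC)c1OCOC)C(Cl)(Cl)Cl | intermediate
4 | 3-[5-bromo-2,3-bis(methoxymethoxy)phenyl]-2,2-dichlorooxirane (racemic, not isolated) | ClC1(Cl)OC1c1cc(Br)cc(OCOC)c1OCOC | intermediate
5 | [5-bromo-2,3-bis(methoxymethoxy)phenyl]acetyl chloride (not isolated) | O=C(Cl)Cc1cc(Br)cc(OCOC)c1OCOC | intermediate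
6 | [5-bromo-2,3-bis(methoxymethoxy)phenyl]acetic acid | OC(=O)Cc1cc(Br)cc(OCOC)c1OCOC | intermediate
7 | [5-bromo-2,3-bis(methoxymethoxy)phenyl]acetic 2,2-dimethylpropanoic anhydride (not isolated) | CC(C)(C)C(=O)OC(=O)Cc1cc(Br)cc(OCOC)c1OCOC | intermediate
8 | (4R)-4-benzyl-3-{[5-bromo-2,3-bis(methoxymethoxy)phenyl]acetyl}-1,3-oxazolidin-2-one | O=C(Cc1cc(Br)cc(OCOC)c1OCOC)N1[C@H](Cc2ccccc2)COC1=O | intermediate
9 | 4-(benzyloxy)-3-methoxybenzaldehyde | COc1cc(C=O)ccc1OCc1ccccc1 | starting material
10 | dibutylboron (Z)-enolate of 8 (not isolated) | CCCCB(CCCC)O/C(=C\c1cc(Br)cc(OCOC)c1OCOC)N1[C@H](Cc2ccccc2)COC1=O | intermediate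
11 | (4R)-4-benzyl-3-{(2R,3R)-3-[4-(benzyloxy)-3-methoxyphenyl]-2-[5-bromo-2,3-bis(methoxymethoxy)phenyl]-3-hydroxypropanoyl}-1,3-oxazolidin-2-one | O=C([C@H](c1cc(Br)cc(OCOC)c1OCOC)[C@@H](O)c1ccc(OCc2ccccc2)c(OC)c1)N1[C@H](Cc2ccccc2)COC1=O | intermediate
12 | (1R,2S)-1-[4-(benzyloxy)-3-methoxyphenyl]-2-[5-bromo-2,3-bis(methoxymethoxy)phenyl]propane-1,3-diol | OC[C@H](c1cc(Br)cc(OCOC)c1OCOC)[C@@H](O)c1ccc(OCc2ccccc2)c(OC)c1 | intermediate
13 | (1R,2S)-1-[4-(benzyloxy)-3-methoxyphenyl]-2-(5-bromo-2,3-dihydroxyphenyl)propane-1,3-diol (not isolated) | OC[C@H](c1cc(Br)cc(O)c1O)[C@@H](O)c1ccc(OCc2ccccc2)c(OC)c1 | intermediate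
14 | (2R,3S)-2-[4-(benzyloxy)-3-methoxyphenyl]-5-bromo-3-(hydroxymethyl)-2,3-dihydro-1-benzofuran-7-ol | COc1cc([C@@H]2Oc3c(O)cc(Br)cc3[C@H]2CO)ccc1OCc1ccccc1 | intermediate
15 | (2R,3S)-7-(benzyloxy)-2-[4-(benzyloxy)-3-methoxyphenyl]-3-[(benzyloxy)methyl]-5-bromo-2,3-dihydro-1-benzofuran | COc1cc([C@@H]2Oc3c(OCc4ccccc4)cc(Br)cc3[C@H]2COCc2ccccc2)ccc1OCc1ccccc1 | intermediate
16 | (2R,3S)-7-(benzyloxy)-2-[4-(benzyloxy)-3-methoxyphenyl]-3-[(benzyloxy)methyl]-5-ethenyl-2,3-dihydro-1-benzofuran | COc1cc([C@@H]2Oc3c(OCc4ccccc4)cc(C=C)cc3[C@H]2COCc2ccccc2)ccc1OCc1ccccc1 | intermediate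
17 | 2,4,6-trihydroxybenzaldehyde | O=Cc1c(O)cc(O)cc1O | starting material
18 | 2,4-bis(benzyloxy)-6-hydroxybenzaldehyde | O=Cc1c(O)cc(OCc2ccccc2)cc1OCc1ccccc1 | intermediate
19 | 3,5-bis(benzyloxy)-2-(dimethoxymethyl)phenol | COC(OC)c1c(O)cc(OCc2ccccc2)cc1OCc1ccccc1 | intermediate
20 | 3,5-bis(benzyloxy)-6-(methoxymethylidene)cyclohexa-2,4-dien-1-one (neutral form of the phenol-oxocarbenium ion; exocyclic geometry not fixed; not isolated) | COC=C1C(=O)C=C(OCc2ccccc2)C=C1OCc1ccccc1 | intermediate
21 | (2S,4S)-5,7-bis(benzyloxy)-2-{(2R,3S)-7-(benzyloxy)-2-[4-(benzyloxy)-3-methoxyphenyl]-3-[(benzyloxy)methyl]-2,3-dihydro-1-benzofuran-5-yl}-4-methoxy-3,4-dihydro-2H-chromene | COc1cc([C@@H]2Oc3c(OCc4ccccc4)cc([C@@H]4C[C@H](OC)c5c(OCc6ccccc6)cc(OCc6ccccc6)cc5O4)cc3[C@H]2COCc2ccccc2)ccc1OCc1ccccc1 | intermediate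
22 | (2S)-5,7-bis(benzyloxy)-2-{(2R,3S)-7-(benzyloxy)-2-[4-(benzyloxy)-3-methoxyphenyl]-3-[(benzyloxy)methyl]-2,3-dihydro-1-benzofuran-5-yl}-3,4-dihydro-2H-chromen-4-ol (C4 epimer mixture, C4 left undefined) | COc1cc([C@@H]2Oc3c(OCc4ccccc4)cc([C@@H]4CC(O)c5c(OCc6ccccc6)cc(OCc6ccccc6)cc5O4)cc3[C@H]2COCc2ccccc2)ccc1OCc1ccccc1 | intermediate
23 | (2S)-5,7-bis(benzyloxy)-2-{(2R,3S)-7-(benzyloxy)-2-[4-(benzyloxy)-3-methoxyphenyl]-3-[(benzyloxy)methyl]-2,3-dihydro-1-benzofuran-5-yl}-2,3-dihydro-4H-chromen-4-one | COc1cc([C@@H]2Oc3c(OCc4ccccc4)cc([C@@H]4CC(=O)c5c(OCc6ccccc6)cc(OCc6ccccc6)cc5O4)cc3[C@H]2COCc2ccccc2)ccc1OCc1ccccc1 | intermediate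
24 | silyhermin B | COc1cc([C@@H]2Oc3c(O)cc([C@@H]4CC(=O)c5c(O)cc(O)cc5O4)cc3[C@H]2CO)ccc1O | target

## Step count and least certain steps

Total step count: 15. Longest linear sequence: 13 steps (steps 1 to 9 and 12 to 15); the branch to 19 (steps 10 and 11) adds two.

**Step 12 (key step).** What may go wrong:
- incomplete facial control by the chiral anion, giving C2 epimers that differ only relative to the remote C2'/C3' pair and are hard to separate;
- weak cis preference in the ring closure;
- C-alkylation of the electron-rich ring A of 19 or 21 by the cation, or self-condensation of 19;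
- cationic oligomerisation of 16;
- ionisation of the C4–OMe bond of 21 under the acid, with loss of methanol.

The C2 purity is best judged at 23, where the two C2 epimers are diastereomers.

Fallback with known chemistry, setting out from 15 and returning at 23: Miyaura borylation of 15 (B2pin2, PdCl2(dppf), KOAc) would give the pinacol boronate F1. A rhodium-catalysed asymmetric conjugate addition of F1 ([Rh(OH)(cod)]2, chiral bisphosphine or diene ligand of the antipode that gives 2S, aqueous dioxane) to 5,7-bis(benzyloxy)chromone F2 would then give 23 directly, bypassing 19 to 22. F2 would be made from 1-[2,4-bis(benzyloxy)-6-hydroxyphenyl]ethanone F3 by condensation with DMF dimethyl acetal and acid-induced ring closure.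

**Step 13.** What may go wrong: ionisation at C4 without capture by water, leading to elimination toward the flav-3-ene or to alkylation of ring A of a second molecule; with too strong an acid, ionisation of C2–O1 and erosion of C2.

Fallback, from 21 back to 23: direct oxidation with DDQ in wet CH2Cl2 at 0 °C (hydride abstraction from C4, hydrolysis of the resulting oxocarbenium ion). This skips 22 and avoids a free C4 cation without a methoxy group; it makes no new compound (F0).

**Step 7.** What may go wrong: fragmentation of the benzylic cation with loss of formaldehyde from the 1,3-diol, acetal formation between the diol and liberated formaldehyde, and incomplete cis-to-trans equilibration.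

Fallback, from 11 back to 14: ring closure before the reductive cleavage. The same acidic methanol applied to 11 would give the dihydrobenzofuran imide F4, which has no free 1,3-diol. LiBH4 reduction of F4 would then give 14.

**Step 3.** What may go wrong: opening of 4 by hydroxide in place of hydride (α-hydroxylation), or over-reduction of 5 to the alcohol.

Fallback, from 2 back to 6: van Leusen reductive cyanation of 2 (TosMIC, t-BuOK, DME, then MeOH, reflux) to the arylacetonitrile F5, then basic hydrolysis (KOH, aqueous EtOH, reflux), which MOM ethers tolerate.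

**Step 15.** What may go wrong: hydrogenolysis of the benzylic C2–O1 or C2'–O1' bonds (ring opening), or reduction of the aryl ketone, before the alkyl benzyl ether is gone.

Fallback, from 23 to 24: non-reductive debenzylation with BCl3 and pentamethylbenzene in CH2Cl2 at −78 °C; it makes no new compound (F0).

## Further compounds

F1 | step 12 | 2-{(2R,3S)-7-(benzyloxy)-2-[4-(benzyloxy)-3-methoxyphenyl]-3-[(benzyloxy)methyl]-2,3-dihydro-1-benzofuran-5-yl}-4,4,5,5-tetramethyl-1,3,2-dioxaborolane | COc1cc([C@@H]2Oc3c(OCc4ccccc4)cc(B4OC(C)(C)C(C)(C)O4)cc3[C@H]2COCc2ccccc2)ccc1OCc1ccccc1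
F2 | step 12 | 5,7-bis(benzyloxy)-4H-chromen-4-one | O=c1ccoc2cc(OCc3ccccc3)cc(OCc3ccccc3)c12
F3 | step 12 | 1-[2,4-bis(benzyloxy)-6-hydroxyphenyl]ethan-1-one | CC(=O)c1c(O)cc(OCc2ccccc2)cc1OCc1ccccc1
F0 | step 13 | none | none
F4 | step 7 | (4R)-4-benzyl-3-{[(2R,3R)-2-[4-(benzyloxy)-3-methoxyphenyl]-5-bromo-7-hydroxy-2,3-dihydro-1-benzofuran-3-yl]carbonyl}-1,3-oxazolidin-2-one | COc1cc([C@@H]2Oc3c(O)cc(Br)cc3[C@H]2C(=O)N2[C@H](Cc3ccccc3)COC2=O)ccc1OCc1ccccc1
F5 | step 3 | [5-bromo-2,3-bis(methoxymethoxy)phenyl]acetonitrile | N#CCc1cc(Br)cc(OCOC)c1OCOC
F0 | step 15 | none | none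
A1 | alternative 1 | methyl 3-(benzyloxy)-5-[(2S)-1-{[tert-butyl(dimethyl)silyl]oxy}-3-(4-hydroxy-3-methoxyphenyl)propan-2-yl]-4-hydroxybenzoate | COC(=O)c1cc(OCc2ccccc2)c(O)c(c1)[C@H](Cc1ccc(O)c(OC)c1)CO[Si](C)(C)C(C)(C)C
A2 | alternative 1 | methyl (2R,3S)-7-(benzyloxy)-3-({[tert-butyl(dimethyl)silyl]oxy}methyl)-2-(4-hydroxy-3-methoxyphenyl)-2,3-dihydro-1-benzofuran-5-carboxylate | COc1cc([C@@H]2Oc3c(OCc4ccccc4)cc(C(=O)OC)cc3[C@H]2CO[Si](C)(C)C(C)(C)C)ccc1O
A3 | alternative 2 | (4S,5R)-5-[4-(benzyloxy)-3-methoxyphenyl]-4-[(benzyloxy)methyl]oxolan-2-one | O=C1C[C@@H](COCc2ccccc2)[C@H](c2ccc(OCc3ccccc3)c(OC)c2)O1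
A4 | alternative 2 | tert-butyl{[(4S,5R)-5-[4-(benzyloxy)-3-methoxyphenyl]-4-[(benzyloxy)methyl]-4,5-dihydrofuran-2-yl]oxy}dimethylsilane | CC(C)(C)[Si](C)(C)OC1=C[C@@H](COCc2ccccc2)[C@H](c2ccc(OCc3ccccc3)c(OC)c2)O1
A5 | alternative 2 | methyl 3-bromo-2-oxo-2H-pyran-5-carboxylate | COC(=O)C1=COC(=O)C(Br)=C1
A6 | alternative 2 | methyl (2R,3S)-2-[4-(benzyloxy)-3-methoxyphenyl]-3-[(benzyloxy)methyl]-7-bromo-2,3-dihydro-1-benzofuran-5-carboxylate | COc1cc([C@@H]2Oc3c(Br)cc(C(=O)OC)cc3[C@H]2COCc2ccccc2)ccc1OCc1ccccc1
A7 | alternative 3 | methyl {3-(benzyloxy)-2-{[4-(benzyloxy)-3-methoxyphenyl]methoxy}-5-bromophenyl}(diazo)acetate | COC(=O)C(=[N+]=[N-])c1cc(Br)cc(OCc2ccccc2)c1OCc1ccc(OCc2ccccc2)c(OC)c1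
A8 | alternative 3 | methyl (2R,3S)-7-(benzyloxy)-2-[4-(benzyloxy)-3-methoxyphenyl]-5-bromo-2,3-dihydro-1-benzofuran-3-carboxylate (cis) | COc1cc([C@@H]2Oc3c(OCc4ccccc4)cc(Br)cc3[C@@H]2C(=O)OC)ccc1OCc1ccccc1
A9 | alternative 3 | methyl (2R,3R)-7-(benzyloxy)-2-[4-(benzyloxy)-3-methoxyphenyl]-5-bromo-2,3-dihydro-1-benzofuran-3-carboxylate (trans) | COc1cc([C@@H]2Oc3c(OCc4ccccc4)cc(Br)cc3[C@H]2C(=O)OC)ccc1OCc1ccccc1
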